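## Retrosynthetic overview

- Lappaol A (31) ⇒ trans-lactone 29 ⇒ enolate alkylation of the β-substituted butyrolactone 26 with the ring-A bromide 28; 26 ⇒ aldehyde 20 by Stobbe condensation, asymmetric hydrogenation and reductive lactonisation.
- The route rests on ring B, the benzene ring of the dihydrobenzofuran: its C7a(–O1)–C7(–OMe)–C6–C5 unit is C3–C6 of a 3-alkoxy-4-methoxy-2-pyrone, and its C3a–C4 unit is a terminal alkyne carried on the O1–C2–C3 tether.
- 20 ⇒ acetal 19 ⇒ pyronyl ether 17: intramolecular pyrone–alkyne [4+2] addition and loss of CO2 form C7a–C3a and C4–C5 and close ring B and the dihydrofuran ring together.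
- 17 ⇒ anti-alkynol 8 (allenylzinc addition to O-benzylvanillin, sets C2 and C3) + diazopyrandione 14 (from a dioxinone), joined by carbenoid O–H insertion with retention at C2.
- Ring order: sacrificial pyrone (step 7) → ring B and dihydrofuran ring (step 11) → lactone (step 15); rings A and C are purchased arenes.

Key step: step 11

Remark: the anti (1S,2R) alkynol maps onto the trans (2S,3R) ring only if its own oxygen becomes O1, so the pyronyl ether is made with retention (O–H insertion) and not by an inverting displacement; the facial sense of the two catalytic reductions (steps 3 and 14) is assigned by analogy with closely related substrates, and the ligand antipode would be used if a first run showed the opposite sense.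

Abbreviations: TBS = tert-butyldimethylsilyl; TMS = trimethylsilyl; Bn = benzyl; DHB = the (2S,3R)-2-(4-benzyloxy-3-methoxyphenyl)-3-(TBS-oxymethyl)-7-methoxy-2,3-dihydrobenzofuran-5-yl group. Benzofuran numbering (O1, C2, C3, C3a, C4–C7, C7a) is used for ring B and the dihydrofuran ring; ring A is the arene on the lactone α-benzyl group, ring C the 2-aryl group.

## Route

Step 1
Reactants: 1 (tert-butyldimethylsilyloxy)acetaldehyde; 2 trimethylsilylacetylene
Product: 3 rac-1-(TBS-oxy)-4-(trimethylsilyl)but-3-yn-2-ol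
Conditions: 2, n-BuLi, THF, −78 °C; then 1, −78 → 0 °C; aq. NH4Cl
Reagents that add atoms: none
Why: 1,2-addition of the lithium acetylide of 2 to aldehyde 1 (acetylide addition) gives the racemic propargylic alcohol, whose stereocentre is set two steps later.

Step 2
Reactants: 3 rac-1-(TBS-oxy)-4-(trimethylsilyl)but-3-yn-2-ol
Product: 4 1-(TBS-oxy)-4-(trimethylsilyl)but-3-yn-2-one
Conditions: Dess–Martin periodinane, CH2Cl2, 0 °C → rt
Reagents that add atoms: none
Why: Dess–Martin oxidation converts the propargylic alcohol into the ynone under neutral conditions that leave both silyl groups in place.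

Step 3
Reactants: 4 1-(TBS-oxy)-4-(trimethylsilyl)but-3-yn-2-one
Product: 5 (S)-1-(TBS-oxy)-4-(trimethylsilyl)but-3-yn-2-ol
Conditions: Ru[(R,R)-TsDPEN](p-cymene) (1 mol%), i-PrOH, rt
Reagents that add atoms: none
Why: Noyori asymmetric transfer hydrogenation of an alkynyl ketone, in which the alkynyl group is the π-substituent recognised by the Ru amido catalyst, so the (R,R)-ligand should deliver hydride to the face that gives the (S)-alcohol (CH2OTBS outranks the alkyne in the CIP order, hence the antipode of the ligand that gives (S)-alkynyl methyl carbinols).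

Step 4
Reactants: 5 (S)-1-(TBS-oxy)-4-(trimethylsilyl)but-3-yn-2-ol
Product: 6 (S)-1-(TBS-oxy)-4-(trimethylsilyl)but-3-yn-2-yl methanesulfonate
Conditions: MsCl, Et3N, CH2Cl2, −78 → −40 °C; used crude
Reagents that add atoms: methanesulfonyl chloride, CS(=O)(=O)Cl
Why: O-sulfonylation leaves the C–O bond intact and gives the (S)-propargylic mesylate needed for SN2' oxidative addition.

Step 5
Reactants: 6 (S)-1-(TBS-oxy)-4-(trimethylsilyl)but-3-yn-2-yl methanesulfonate; 7 4-benzyloxy-3-methoxybenzaldehyde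
Product: 8 (1S,2R)-1-(4-benzyloxy-3-methoxyphenyl)-2-(TBS-oxymethyl)-4-(trimethylsilyl)but-3-yn-1-ol (anti)
Conditions: Pd(OAc)2 (5 mol%), PPh3 (5 mol%), Et2Zn (3 equiv), THF, −78 → −20 °C; aq. NH4Cl
Reagents that add atoms: none
Why: Marshall propargylation, in which zerovalent palladium displaces the mesylate in an anti SN2' sense, transmetalation gives a configurationally defined allenylzinc, and its SE2' addition to 7 through a closed six-membered transition state places the new C–C bond anti to the departed mesylate (future C3 = R) and the aryl group anti to CH2OTBS (future C2 = S), the minor syn isomer being removed by chromatography.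

Step 6
Reactants: 9 2,2,6-trimethyl-4H-1,3-dioxin-4-one; 10 methyl dimethoxyacetate
Product: 11 6-(3,3-dimethoxy-2-oxopropyl)-2,2-dimethyl-4H-1,3-dioxin-4-one
Conditions: 9 (2.2 equiv), LDA (2.2 equiv), THF, −78 °C; then 10, −78 → −30 °C; aq. NH4Cl
Reagents that add atoms: none
Why: vinylogous Claisen condensation, in which the lithium dienolate of 9 is acylated at its γ-carbon by the activated ester 10 and the second equivalent of dienolate stores the product as its enolate.

Step 7
Reactants: 11 6-(3,3-dimethoxy-2-oxopropyl)-2,2-dimethyl-4H-1,3-dioxin-4-one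
Product: 13 6-(dimethoxymethyl)-4-hydroxy-2H-pyran-2-one, via acylketene 12 (not isolated)
Conditions: toluene, reflux
Reagents that add atoms: none
Why: thermal retro-[4+2] of the dioxinone releases acetone and an acylketene, which is captured by the enol oxygen of the diketone (lactonisation) to give the 4-hydroxy-2-pyrone.

Step 8
Reactants: 13 6-(dimethoxymethyl)-4-hydroxy-2H-pyran-2-one
Product: 14 3-diazo-6-(dimethoxymethyl)-2H-pyran-2,4(3H)-dione
Conditions: 4-acetamidobenzenesulfonyl azide, Et3N, MeCN, 0 °C → rt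
Reagents that add atoms: 4-acetamidobenzenesulfonyl azide, CC(=O)Nc1ccc(cc1)S(=O)(=O)N=[N+]=[N-]
Why: Regitz diazo transfer to the nucleophilic C3 of the cyclic 1,3-dicarbonyl system.

Step 9
Reactants: 8 (1S,2R)-1-(4-benzyloxy-3-methoxyphenyl)-2-(TBS-oxymethyl)-4-(trimethylsilyl)but-3-yn-1-ol; 14 3-diazo-6-(dimethoxymethyl)-2H-pyran-2,4(3H)-dione
Product: 15 3-{[(1S,2R)-1-(4-benzyloxy-3-methoxyphenyl)-2-(TBS-oxymethyl)-4-(trimethylsilyl)but-3-yn-1-yl]oxy}-6-(dimethoxymethyl)-4-hydroxy-2H-pyran-2-one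
Conditions: Rh2(OAc)4 (2 mol%), ClCH2CH2Cl, 70 °C, slow addition of 14 (1.5 equiv); used without storage
Reagents that add atoms: none
Why: dirhodium-carbenoid O–H insertion, in which the electrophilic carbenoid from 14 is captured by the hydroxyl oxygen of 8 and a proton shift gives the enol ether, so the benzylic C–O bond of 8 is never broken and its S configuration is retained, while the silyl cap keeps the alkyne away from the carbenoid.

Step 10
Reactants: 15 3-{[(1S,2R)-1-(4-benzyloxy-3-methoxyphenyl)-2-(TBS-oxymethyl)-4-(trimethylsilyl)but-3-yn-1-yl]oxy}-6-(dimethoxymethyl)-4-hydroxy-2H-pyran-2-one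
Product: 17 3-{[(1S,2R)-1-(4-benzyloxy-3-methoxyphenyl)-2-(TBS-oxymethyl)but-3-yn-1-yl]oxy}-6-(dimethoxymethyl)-4-methoxy-2H-pyran-2-one, via desilylated pyronol 16 (not isolated)
Conditions: K2CO3, MeOH, rt; evaporate; then Me2SO4, K2CO3, acetone, 50 °C
Reagents that add atoms: dimethyl sulfate, COS(=O)(=O)OC
Why: methanolysis of the alkynyl C–Si bond (the pyronol sits as its unreactive potassium salt) followed by O-methylation of the vinylogous carboxylate, which with a hard methylating agent should give the 4-methoxy-2-pyrone rather than the 2-methoxy-4-pyranone.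

Step 11
Reactants: 17 3-{[(1S,2R)-1-(4-benzyloxy-3-methoxyphenyl)-2-(TBS-oxymethyl)but-3-yn-1-yl]oxy}-6-(dimethoxymethyl)-4-methoxy-2H-pyran-2-one
Product: 19 (2S,3R)-2-(4-benzyloxy-3-methoxyphenyl)-3-(TBS-oxymethyl)-5-(dimethoxymethyl)-7-methoxy-2,3-dihydrobenzofuran, via bicyclic lactone adduct 18 (not isolated)
Conditions: degassed toluene (0.005 M), BHT (10 mol%), base-washed sealed tube, 170–190 °C
Reagents that add atoms: none
Why: Proposed new method: on heating, the tethered terminal alkyne should add across C3 and C6 of the pyrone diene (internal alkyne carbon to C3, terminal carbon to C6) to give the 2-oxabicyclo[2.2.2]octadienone 18, which loses CO2 by cycloreversion and aromatises; the closest known reaction type is the intramolecular 2-pyrone–alkyne Diels–Alder reaction with CO2 extrusion, and the same tether topology is known for heteroatom-tethered alkynyl azines that give fused five-membered rings after loss of N2. Ring B is closed as a six-membered carbocycle by the [4+2] addition (bonds C7a–C3a and C4–C5), and the dihydrofuran ring is closed in the same event as a five-membered ring in the type 1 intramolecular mode, the three-atom O1–C2–C3 tether joining the diene terminus to the proximal alkyne carbon. No stereocentre is created: the two bridgeheads of 18 are transient and vanish on aromatisation, and C2 and C3 lie in the tether and are untouched, so the anti (1S,2R) array of 17 becomes the trans (2S,3R) ring. The step needs regioselectivity, which the tether enforces because it can bring only the internal alkyne carbon to C3, and chemoselectivity over thermal heterolysis of the benzylic C2–O bond, which is served by a non-polar, acid-free medium at high dilution. The pyrone is electron-rich and the alkyne unactivated, so temperatures near 180 °C are expected to be needed; the oxygen link and the vicinal substituents on the tether should raise the population of the reactive conformer.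

Step 12
Reactants: 19 (2S,3R)-2-(4-benzyloxy-3-methoxyphenyl)-3-(TBS-oxymethyl)-5-(dimethoxymethyl)-7-methoxy-2,3-dihydrobenzofuran
Product: 20 (2S,3R)-2-(4-benzyloxy-3-methoxyphenyl)-3-(TBS-oxymethyl)-7-methoxy-2,3-dihydrobenzofuran-5-carbaldehyde (DHB–CHO)
Conditions: PPTS (10 mol%), acetone/H2O 10:1, rt
Reagents that add atoms: water, O
Why: acid-catalysed hydrolysis of an electron-rich aryl dimethyl acetal, mild enough to spare the primary silyl ether and the benzylic C2–O bond.

Step 13
Reactants: 20 DHB–CHO; 21 dimethyl succinate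
Product: 23 (E)-4-DHB-3-(methoxycarbonyl)but-3-enoic acid, via paraconic ester 22 (not isolated)
Conditions: 21 (3 equiv), NaOMe (3 equiv), MeOH, reflux; then cold dilute HCl to pH 3
Reagents that add atoms: none
Why: Stobbe condensation, in which aldol addition of the succinate enolate, lactonisation to the paraconic ester and E1cB ring opening give the (E)-arylidene half-ester with the free acid on the methylene arm.

Step 14
Reactants: 23 (E)-4-DHB-3-(methoxycarbonyl)but-3-enoic acid
Product: 24 (R)-4-DHB-3-(methoxycarbonyl)butanoic acid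
Conditions: [Rh(cod)((S,S)-Et-DuPHOS)]BF4 (1 mol%), NaOMe (10 mol%), MeOH, H2 (5 atm), rt
Reagents that add atoms: none
Why: Rh–DuPHOS asymmetric hydrogenation of a Stobbe-type itaconate half-ester, in which the carboxylate chelates rhodium and the (S,S)-ligand is expected to direct hydrogen to the face that gives the (R)-succinate, the benzyl ethers being inert to the homogeneous catalyst.

Step 15
Reactants: 24 (R)-4-DHB-3-(methoxycarbonyl)butanoic acid
Product: 26 (R)-4-(DHB-methyl)dihydrofuran-2(3H)-one, via hydroxy acid 25 (not isolated)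
Conditions: KOH (1.0 equiv), EtOH, 0 °C; CaCl2, NaBH4, EtOH, 0 °C → rt; cold dilute HCl to pH 3; then PPTS (cat.), toluene, 40 °C
Reagents that add atoms: none
Why: Ca(BH4)2 formed in the flask reduces the methyl ester but not the carboxylate salt, and acidification closes the γ-hydroxy acid to the β-substituted γ-butyrolactone (lactonisation) without touching the stereocentre.

Step 16
Reactants: 27 4-benzyloxy-3-methoxybenzyl alcohol
Product: 28 4-benzyloxy-3-methoxybenzyl bromide
Conditions: PBr3 (0.4 equiv), Et2O, 0 °C; used at once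
Reagents that add atoms: phosphorus tribromide, BrP(Br)Br
Why: conversion of a benzylic alcohol into the bromide by SN2 displacement of its phosphite ester.

Step 17
Reactants: 26 (R)-4-(DHB-methyl)dihydrofuran-2(3H)-one; 28 4-benzyloxy-3-methoxybenzyl bromide
Product: 29 (3R,4R)-3-(4-benzyloxy-3-methoxybenzyl)-4-(DHB-methyl)dihydrofuran-2(3H)-one
Conditions: LiHMDS, THF, −78 °C; then 28, DMPU, −78 → −40 °C
Reagents that add atoms: none
Why: alkylation of the lithium lactone enolate by the benzylic bromide occurs anti to the β-substituent, which sets the α-centre R and gives the trans-2,3-dibenzylbutyrolactone.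

Step 18
Reactants: 29 (3R,4R)-3-(4-benzyloxy-3-methoxybenzyl)-4-(DHB-methyl)dihydrofuran-2(3H)-one
Product: 30 (3R,4R)-3-(4-benzyloxy-3-methoxybenzyl)-4-{[(2S,3R)-2-(4-benzyloxy-3-methoxyphenyl)-3-(hydroxymethyl)-7-methoxy-2,3-dihydrobenzofuran-5-yl]methyl}dihydrofuran-2(3H)-one
Conditions: HF·pyridine, pyridine/THF, 0 °C → rt
Reagents that add atoms: none
Why: fluoride cleavage of the primary silyl ether under buffered conditions that should neither epimerise the lactone nor open the dihydrofuran ring.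

Step 19
Reactants: 30 (3R,4R)-3-(4-benzyloxy-3-methoxybenzyl)-4-{[(2S,3R)-2-(4-benzyloxy-3-methoxyphenyl)-3-(hydroxymethyl)-7-methoxy-2,3-dihydrobenzofuran-5-yl]methyl}dihydrofuran-2(3H)-one
Product: 31 Lappaol A
Conditions: H2 (1 atm), 10% Pd/C, EtOAc/EtOH, rt; stopped after uptake of 2 equiv
Reagents that add atoms: none
Why: hydrogenolysis of the two aryl benzyl ethers over Pd/C should be much faster than cleavage of the hindered cyclic benzylic C2–O bond and releases both phenols to give the target.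

## Compound list

1 | (tert-butyldimethylsilyloxy)acetaldehyde | O=CCO[Si](C)(C)C(C)(C)C | starting material
2 | trimethylsilylacetylene | C#C[Si](C)(C)C | starting material
3 | rac-1-(TBS-oxy)-4-(trimethylsilyl)but-3-yn-2-ol | C[Si](C)(C)C#CC(O)CO[Si](C)(C)C(C)(C)C | intermediate
4 | 1-(TBS-oxy)-4-(trimethylsilyl)but-3-yn-2-one | C[Si](C)(C)C#CC(=O)CO[Si](C)(C)C(C)(C)C | intermediate
5 | (S)-1-(TBS-oxy)-4-(trimethylsilyl)but-3-yn-2-ol | C[Si](C)(C)C#C[C@H](O)CO[Si](C)(C)C(C)(C)C | intermediate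
6 | (S)-1-(TBS-oxy)-4-(trimethylsilyl)but-3-yn-2-yl methanesulfonate | C[Si](C)(C)C#C[C@H](OS(C)(=O)=O)CO[Si](C)(C)C(C)(C)C | intermediate
7 | 4-benzyloxy-3-methoxybenzaldehyde | COc1cc(C=O)ccc1OCc1ccccc1 | starting material
8 | (1S,2R)-1-(4-benzyloxy-3-methoxyphenyl)-2-(TBS-oxymethyl)-4-(trimethylsilyl)but-3-yn-1-ol | COc1cc(ccc1OCc1ccccc1)[C@@H](O)[C@@H](CO[Si](C)(C)C(C)(C)C)C#C[Si](C)(C)C | intermediate
9 | 2,2,6-trimethyl-4H-1,3-dioxin-4-one | CC1=CC(=O)OC(C)(C)O1 | starting material
10 | methyl dimethoxyacetate | COC(OC)C(=O)OC | starting material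
11 | 6-(3,3-dimethoxy-2-oxopropyl)-2,2-dimethyl-4H-1,3-dioxin-4-one | COC(OC)C(=O)CC1=CC(=O)OC(C)(C)O1 | intermediate
12 | 6,6-dimethoxy-3,5-dioxohex-1-en-1-one (acylketene, formed in the flask) | COC(OC)C(=O)CC(=O)C=C=O | intermediate
13 | 6-(dimethoxymethyl)-4-hydroxy-2H-pyran-2-one | COC(OC)C1=CC(O)=CC(=O)O1 | intermediate
14 | 3-diazo-6-(dimethoxymethyl)-2H-pyran-2,4(3H)-dione | COC(OC)C1=CC(=O)C(=[N+]=[N-])C(=O)O1 | intermediate
15 | 3-{[(1S,2R)-1-(4-benzyloxy-3-methoxyphenyl)-2-(TBS-oxymethyl)-4-(trimethylsilyl)but-3-yn-1-yl]oxy}-6-(dimethoxymethyl)-4-hydroxy-2H-pyran-2-one | O=C1OC(C(OC)OC)=CC(O)=C1O[C@H](c1ccc(OCc2ccccc2)c(OC)c1)[C@@H](CO[Si](C)(C)C(C)(C)C)C#C[Si](C)(C)C | intermediate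
16 | 3-{[(1S,2R)-1-(4-benzyloxy-3-methoxyphenyl)-2-(TBS-oxymethyl)but-3-yn-1-yl]oxy}-6-(dimethoxymethyl)-4-hydroxy-2H-pyran-2-one (formed in the flask as its potassium salt) | O=C1OC(C(OC)OC)=CC(O)=C1O[C@H](c1ccc(OCc2ccccc2)c(OC)c1)[C@@H](CO[Si](C)(C)C(C)(C)C)C#C | intermediate
17 | 3-{[(1S,2R)-1-(4-benzyloxy-3-methoxyphenyl)-2-(TBS-oxymethyl)but-3-yn-1-yl]oxy}-6-(dimethoxymethyl)-4-methoxy-2H-pyran-2-one | O=C1OC(C(OC)OC)=CC(OC)=C1O[C@H](c1ccc(OCc2ccccc2)c(OC)c1)[C@@H](CO[Si](C)(C)C(C)(C)C)C#C | intermediate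
18 | bicyclic lactone adduct: 2-oxabicyclo[2.2.2]octa-5,7-dien-3-one fused to the dihydrofuran ring, bridgehead configuration undefined (formed in the flask) | O=C1OC2(C(OC)OC)C=C(OC)C13O[C@H](c1ccc(OCc4ccccc4)c(OC)c1)[C@@H](CO[Si](C)(C)C(C)(C)C)C3=C2 | intermediate
19 | (2S,3R)-2-(4-benzyloxy-3-methoxyphenyl)-3-(TBS-oxymethyl)-5-(dimethoxymethyl)-7-methoxy-2,3-dihydrobenzofuran | COC(OC)c1cc(OC)c2c(c1)[C@H](CO[Si](C)(C)C(C)(C)C)[C@@H](c1ccc(OCc3ccccc3)c(OC)c1)O2 | intermediate
20 | (2S,3R)-2-(4-benzyloxy-3-methoxyphenyl)-3-(TBS-oxymethyl)-7-methoxy-2,3-dihydrobenzofuran-5-carbaldehyde | O=Cc1cc(OC)c2c(c1)[C@H](CO[Si](C)(C)C(C)(C)C)[C@@H](c1ccc(OCc3ccccc3)c(OC)c1)O2 | intermediate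
21 | dimethyl succinate | COC(=O)CCC(=O)OC | starting material
22 | methyl 2-DHB-5-oxotetrahydrofuran-3-carboxylate (paraconic ester, new centres undefined, formed in the flask) | COC(=O)C1CC(=O)OC1c1cc(OC)c2c(c1)[C@H](CO[Si](C)(C)C(C)(C)C)[C@@H](c1ccc(OCc3ccccc3)c(OC)c1)O2 | intermediate
23 | (E)-4-DHB-3-(methoxycarbonyl)but-3-enoic acid | COC(=O)/C(=C/c1cc(OC)c2c(c1)[C@H](CO[Si](C)(C)C(C)(C)C)[C@@H](c1ccc(OCc3ccccc3)c(OC)c1)O2)CC(=O)O | intermediate
24 | (R)-4-DHB-3-(methoxycarbonyl)butanoic acid | COC(=O)[C@H](Cc1cc(OC)c2c(c1)[C@H](CO[Si](C)(C)C(C)(C)C)[C@@H](c1ccc(OCc3ccccc3)c(OC)c1)O2)CC(=O)O | intermediate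
25 | (R)-4-DHB-3-(hydroxymethyl)butanoic acid (formed in the flask) | OC[C@H](Cc1cc(OC)c2c(c1)[C@H](CO[Si](C)(C)C(C)(C)C)[C@@H](c1ccc(OCc3ccccc3)c(OC)c1)O2)CC(=O)O | intermediate
26 | (R)-4-(DHB-methyl)dihydrofuran-2(3H)-one | O=C1C[C@@H](Cc2cc(OC)c3c(c2)[C@H](CO[Si](C)(C)C(C)(C)C)[C@@H](c2ccc(OCc4ccccc4)c(OC)c2)O3)CO1 | intermediate
27 | 4-benzyloxy-3-methoxybenzyl alcohol | COc1cc(CO)ccc1OCc1ccccc1 | starting material
28 | 4-benzyloxy-3-methoxybenzyl bromide | COc1cc(CBr)ccc1OCc1ccccc1 | intermediate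
29 | (3R,4R)-3-(4-benzyloxy-3-methoxybenzyl)-4-(DHB-methyl)dihydrofuran-2(3H)-one | COc1cc(C[C@H]2C(=O)OC[C@@H]2Cc2cc(OC)c3c(c2)[C@H](CO[Si](C)(C)C(C)(C)C)[C@@H](c2ccc(OCc4ccccc4)c(OC)c2)O3)ccc1OCc1ccccc1 | intermediate
30 | (3R,4R)-3-(4-benzyloxy-3-methoxybenzyl)-4-{[(2S,3R)-2-(4-benzyloxy-3-methoxyphenyl)-3-(hydroxymethyl)-7-methoxy-2,3-dihydrobenzofuran-5-yl]methyl}dihydrofuran-2(3H)-one | COc1cc(C[C@H]2C(=O)OC[C@@H]2Cc2cc(OC)c3c(c2)[C@H](CO)[C@@H](c2ccc(OCc4ccccc4)c(OC)c2)O3)ccc1OCc1ccccc1 | intermediate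
31 | Lappaol A | COc1cc(C[C@H]2C(=O)OC[C@@H]2Cc2cc(OC)c3c(c2)[C@H](CO)[C@@H](c2ccc(O)c(OC)c2)O3)ccc1O | target

## Step count and risks

Total step count: 19. Longest linear sequence: 15 steps (1–5, 9–15, 17–19).

**Step 11 (most likely to fail).** The cycloaddition may not start below the temperature at which the benzylic C2–O bond ionises, which would lead to loss of the pyronol and elimination to an enyne, or to slow thermal erosion of the acetal.
Fallback (sets out from 28, rejoins at 19): the pyrone cycloaddition is replaced by a known carbenoid C–H insertion that closes the dihydrofuran ring onto a purchased ring B. Commercial 5-iodovanillin is O-alkylated with 28 (K2CO3, DMF) to give 4-[(4-benzyloxy-3-methoxybenzyl)oxy]-3-iodo-5-methoxybenzaldehyde F1. Its aldehyde is masked (HC(OMe)3, MeOH, cat. TsOH) as the dimethyl acetal F2. Palladium-catalysed coupling of the aryl iodide with methyl diazoacetate (Pd(PPh3)4, Ag2CO3, Et3N, toluene) gives the aryldiazoacetate F3. Enantioselective intramolecular C–H insertion into the benzylic ether CH2 with a chiral dirhodium carboxylate (Rh2(S-PTTL)4 or its antipode, chosen for the 2S series) gives the cis-2,3-dihydrobenzofuran ester F4. NaOMe in MeOH epimerises C3 to give the trans ester F5. LiAlH4 reduces it to the trans alcohol F6, and TBSCl/imidazole returns 19.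

**Step 9.** The carbenoid may be consumed by dimerisation, or by a second insertion into the acidic enol O–H of the product, faster than it is captured by the hindered secondary hydroxyl group.
Fallback (sets out from 14 and 8, rejoins at 19): the ether is made by Mitsunobu displacement and C2 is corrected thermodynamically after ring closure. Insertion of 14 into the O–H bond of benzyl alcohol, an unhindered primary alcohol (Rh2(OAc)4), gives 3-(benzyloxy)-6-(dimethoxymethyl)-4-hydroxy-2H-pyran-2-one F7. O-Methylation (Me2SO4, K2CO3, acetone) gives the 4-methoxy compound F8, and hydrogenolysis (H2, Pd/C) gives 6-(dimethoxymethyl)-3-hydroxy-4-methoxy-2H-pyran-2-one F9. Alkynol 8 is C-desilylated (K2CO3, MeOH) to the terminal alkynol F10. Mitsunobu coupling of F9 with F10 (PPh3, DIAD, toluene, 0 °C) goes with inversion at the benzylic carbon and gives the (1R,2R) pyronyl ether F11, the C1 epimer of 17; partial loss of configuration here is harmless. F11 is taken through the conditions of step 11 to the cis-dihydrobenzofuran F12. Brief treatment with anhydrous acid (camphorsulfonic acid, dry CH2Cl2) opens the benzylic C2–O bond reversibly through the 4-benzyloxybenzyl cation and recloses it to the more stable trans isomer 19, the known cis-to-trans equilibration of 2-aryl-2,3-dihydrobenzofurans.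

**Step 14.** Hydrogenation of the hindered trisubstituted alkene may be slow and poorly face-selective, and forcing it invites hydrogenolytic damage.
Fallback (sets out from 20, rejoins at 26; it also bypasses step 13): the succinate stereocentre is set by auxiliary-controlled alkylation instead of hydrogenation. Aldehyde 20 is reduced (NaBH4, MeOH) to the benzylic alcohol DHB–CH2OH F13 and converted (CBr4, PPh3, CH2Cl2, 0 °C) into the bromide DHB–CH2Br F14. The acyl oxazolidinone methyl 4-[(4R)-4-benzyl-2-oxo-1,3-oxazolidin-3-yl]-4-oxobutanoate F15 is made from (R)-4-benzyl-2-oxazolidinone (n-BuLi, THF, −78 °C) and methyl 4-chloro-4-oxobutanoate. Its sodium enolate (NaHMDS, THF, −78 °C) is alkylated by F14 on the face away from the benzyl group of the auxiliary (Evans alkylation) to give the (R)-alkylated imide F16. LiBH4 (THF, 1 equiv H2O, 0 °C) cleaves the imide reductively to the hydroxy ester methyl (R)-4-hydroxy-3-(DHB-methyl)butanoate F17, which closes to 26 with a catalytic amount of PPTS.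

## Further compounds

F1 | step 11 | 4-[(4-benzyloxy-3-methoxybenzyl)oxy]-3-iodo-5-methoxybenzaldehyde | COc1cc(C=O)cc(I)c1OCc1ccc(OCc2ccccc2)c(OC)c1
F2 | step 11 | 2-[(4-benzyloxy-3-methoxybenzyl)oxy]-5-(dimethoxymethyl)-1-iodo-3-methoxybenzene | COC(OC)c1cc(OC)c(OCc2ccc(OCc3ccccc3)c(OC)c2)c(I)c1
F3 | step 11 | methyl 2-diazo-2-{2-[(4-benzyloxy-3-methoxybenzyl)oxy]-5-(dimethoxymethyl)-3-methoxyphenyl}acetate | COC(OC)c1cc(OC)c(OCc2ccc(OCc3ccccc3)c(OC)c2)c(c1)C(=[N+]=[N-])C(=O)OC
F4 | step 11 | methyl (2S,3R)-2-(4-benzyloxy-3-methoxyphenyl)-5-(dimethoxymethyl)-7-methoxy-2,3-dihydrobenzofuran-3-carboxylate (cis) | COC(OC)c1cc(OC)c2c(c1)[C@@H](C(=O)OC)[C@@H](c1ccc(OCc3ccccc3)c(OC)c1)O2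
F5 | step 11 | methyl (2S,3S)-2-(4-benzyloxy-3-methoxyphenyl)-5-(dimethoxymethyl)-7-methoxy-2,3-dihydrobenzofuran-3-carboxylate (trans) | COC(OC)c1cc(OC)c2c(c1)[C@H](C(=O)OC)[C@@H](c1ccc(OCc3ccccc3)c(OC)c1)O2
F6 | step 11 | [(2S,3R)-2-(4-benzyloxy-3-methoxyphenyl)-5-(dimethoxymethyl)-7-methoxy-2,3-dihydrobenzofuran-3-yl]methanol | COC(OC)c1cc(OC)c2c(c1)[C@H](CO)[C@@H](c1ccc(OCc3ccccc3)c(OC)c1)O2
F7 | step 9 | 3-(benzyloxy)-6-(dimethoxymethyl)-4-hydroxy-2H-pyran-2-one | COC(OC)C1=CC(O)=C(OCc2ccccc2)C(=O)O1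
F8 | step 9 | 3-(benzyloxy)-6-(dimethoxymethyl)-4-methoxy-2H-pyran-2-one | COC(OC)C1=CC(OC)=C(OCc2ccccc2)C(=O)O1
F9 | step 9 | 6-(dimethoxymethyl)-3-hydroxy-4-methoxy-2H-pyran-2-one | COC(OC)C1=CC(OC)=C(O)C(=O)O1
F10 | step 9 | (1S,2R)-1-(4-benzyloxy-3-methoxyphenyl)-2-(TBS-oxymethyl)but-3-yn-1-ol | COc1cc(ccc1OCc1ccccc1)[C@@H](O)[C@@H](CO[Si](C)(C)C(C)(C)C)C#C
F11 | step 9 | 3-{[(1R,2R)-1-(4-benzyloxy-3-methoxyphenyl)-2-(TBS-oxymethyl)but-3-yn-1-yl]oxy}-6-(dimethoxymethyl)-4-methoxy-2H-pyran-2-one | O=C1OC(C(OC)OC)=CC(OC)=C1O[C@@H](c1ccc(OCc2ccccc2)c(OC)c1)[C@@H](CO[Si](C)(C)C(C)(C)C)C#C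
F12 | step 9 | (2R,3R)-2-(4-benzyloxy-3-methoxyphenyl)-3-(TBS-oxymethyl)-5-(dimethoxymethyl)-7-methoxy-2,3-dihydrobenzofuran (cis) | COC(OC)c1cc(OC)c2c(c1)[C@H](CO[Si](C)(C)C(C)(C)C)[C@H](c1ccc(OCc3ccccc3)c(OC)c1)O2
F13 | step 14 | [(2S,3R)-2-(4-benzyloxy-3-methoxyphenyl)-3-(TBS-oxymethyl)-7-methoxy-2,3-dihydrobenzofuran-5-yl]methanol | OCc1cc(OC)c2c(c1)[C@H](CO[Si](C)(C)C(C)(C)C)[C@@H](c1ccc(OCc3ccccc3)c(OC)c1)O2
F14 | step 14 | (2S,3R)-2-(4-benzyloxy-3-methoxyphenyl)-5-(bromomethyl)-3-(TBS-oxymethyl)-7-methoxy-2,3-dihydrobenzofuran | BrCc1cc(OC)c2c(c1)[C@H](CO[Si](C)(C)C(C)(C)C)[C@@H](c1ccc(OCc3ccccc3)c(OC)c1)O2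
F15 | step 14 | methyl 4-[(4R)-4-benzyl-2-oxo-1,3-oxazolidin-3-yl]-4-oxobutanoate | COC(=O)CCC(=O)N1[C@H](Cc2ccccc2)COC1=O
F16 | step 14 | methyl (3R)-4-[(4R)-4-benzyl-2-oxo-1,3-oxazolidin-3-yl]-3-(DHB-methyl)-4-oxobutanoate | COC(=O)C[C@@H](Cc1cc(OC)c2c(c1)[C@H](CO[Si](C)(C)C(C)(C)C)[C@@H](c1ccc(OCc3ccccc3)c(OC)c1)O2)C(=O)N1[C@H](Cc2ccccc2)COC1=O
F17 | step 14 | methyl (3R)-4-hydroxy-3-(DHB-methyl)butanoate | COC(=O)C[C@@H](Cc1cc(OC)c2c(c1)[C@H](CO[Si](C)(C)C(C)(C)C)[C@@H](c1ccc(OCc3ccccc3)c(OC)c1)O2)CO
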